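**One step.** In a one-step world, with the rate proportional to substrate and to catalyst, the fraction of substrate left in one flask is a power of the fraction left at the same time in another, and the power is their catalyst ratio.

| flask | substrate | partner | catalyst | product | time |
|---|---|---|---|---|---|
| gamma | 300 mM | 750 mM | 9.00 mM |  |  |
| beta | 150 mM | 750 mM | 9.00 mM |  |  |
| alpha | 300 mM | 750 mM | 9.00 mM | 150 mM |  |
| theta | 300 mM | 750 mM | 45.0 mM |  | 5.0 min |

- gamma run (time / min: [substrate] / mM): 0.83: 266.1; 1.7: 242.3; 2.5: 217.8; 3.3: 208.6; 4.2: 194.0; 5.0: 180.2
- beta run (time / min: [substrate] / mM): 0.83: 132.7; 1.7: 119.6; 2.5: 109.6; 3.3: 102.1; 4.2: 97.0; 5.0: 90.3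
- alpha run (time / min: [substrate] / mM): 0.83: 256.7; 1.7: 222.9; 2.5: 202.4; 3.3: 186.8; 4.2: 171.1; 5.0: 159.4

(each reading ± 2 mM)

1. the exponent of [substrate] in the starting rate at the charge of the gamma run (at the point where two percent of the substrate have become product) (one fixed amount of product, the same in the runs compared)
2. substrate in the theta run at 5.0 min, as a share of the substrate charged

- Overall: substrate + partner -> product, with catalyst as catalyst.
- Constant volume, constant temperature.
- An order is taken over about fifteen percent of the charge, up and down.

**Main step.** Gamma and beta keep 0.601 and 0.602 of their charges at 5.0 min, and the first drops give us a rough substrate exponent of 0.971. Theta has 5.00 times gamma's catalyst, so theta should keep 7.82%, a logarithmic loss (ln of charge over substrate left) of 2.55. Gamma's slowing with time comes along inside that loss.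

**Product added.** Alpha's first drop is 1.28 times gamma's. We read product as extra catalyst, each unit worth 0.0166 of a unit of catalyst. A whole charge turned then raises the rate by a fraction 0.555 in gamma but 0.111 in theta, less than in gamma. We take the mean fraction turned as two thirds of the end value: 0.266 for gamma and 0.615 for theta. Theta's share left becomes 9.33%.

**Partner drawn.** Now we also take the rate as proportional to partner, as our assumption; gamma, beta and alpha all start at 750 mM of it. A whole charge turned removes a fraction 0.400 of gamma's partner. The tilt, the net fractional change of the rate constant per whole charge turned, is the product gain minus the partner draw. It comes to 0.155 for gamma, 0.0773 for beta and −0.289 for theta. Theta's logarithmic loss is therefore scaled by 0.790, and our reckoning leaves 13.4%.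

**The forecast.** It gives a substrate exponent of 1 (0.85 to 1.15) and 9% left (3% to 24%), noting “Catalyst order is untested, and decay may be faster at high loading”. Our 13.4% stands above its value, inside its range.

**The flask.** The substrate exponent is 1.1, and theta keeps 14.5%.

    catalyst + substrate + partner → product + catalyst (25.56 /M²/min)
    substrate + partner + product → 2 product (0.5064 /M²/min)
    2 partner → lost reagent (0.2772 /M/min)

At its charge, theta's partner has a first half-life of 2.41 min by the loss step alone. Theta's logarithmic loss comes to 0.757 of 2.55, where the tilt gave 0.790. Beta's tilt of 0.0773 lies 0.0777 below gamma's 0.155, and product reaches 0.5 of the charge at 9.98 min in beta and 9.98 min in gamma.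

(The earlier runs and the new flask were computed on assumed constants; scatter was added.)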